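The tridepside is cut at its two aryl ester bonds; rings A and B are the same orsellinate, so one acid serves both. In ring A the a6 methyl and the a1 carboxyl are neighbours, and a1 alone has an oxygen-bearing neighbour (a2). The key step uses this: 1-(benzyloxy)-3-fluoro-5-(triisopropylsilyloxy)benzene, a fluororesorcinol with two different oxygen protecting groups, is turned into the a1–a6 aryne, which takes up methyl at a6 and carbon dioxide at a1 in one flask, forming both carbon–carbon bonds and leaving the a2 and a4 oxygens distinguishable. The acid then enters ring A as its benzyl ester and ring B as such; ring C is made separately and hydrogenolysis finishes.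

Key step: step 3

Remark on labels: ring A is the free-acid ring (a1 CO2H, a2 OH, a4 ester oxygen, a6 CH3); ring B is the middle ring (b1 acyl carbon, b2 OH, b4 ester oxygen, b6 CH3); ring C is the terminal 2,4,5-trihydroxy-6-methylbenzoyl ring (c1 acyl carbon, c6 CH3).

Assumption: the target has no stereocentre, and 5-fluorobenzene-1,3-diol and 2,4-dihydroxy-6-methylbenzaldehyde are taken as commercial.

Remark on the precursor: the structures of the key-step precursor and product are consistent with the target and are kept. Benzyl on the a2 oxygen coordinates lithium and is removed by the final hydrogenolysis. Triisopropylsilyl on the a4 oxygen is bulky, non-directing and stable to n-BuLi.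

Step 1
Reactants: 1 5-fluorobenzene-1,3-diol; 2 benzyl bromide
Product: 3 3-(benzyloxy)-5-fluorophenol
Conditions: BnBr (0.9 equiv), K2CO3, acetone, reflux
Reagents that add atoms: benzyl bromide (2), BrCc1ccccc1
Why: Williamson ether synthesis on a symmetrical diol, run with a deficiency of BnBr so that the mono-ether should be the main product of a statistical mixture and is separated by polarity from recovered diol and the bis-ether.

Step 2
Reactants: 3 3-(benzyloxy)-5-fluorophenol; 4 triisopropylsilyl chloride
Product: 5 1-(benzyloxy)-3-fluoro-5-(triisopropylsilyloxy)benzene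
Conditions: TIPSCl, imidazole, DMF, rt
Reagents that add atoms: triisopropylsilyl chloride (4), CC(C)[Si](Cl)(C(C)C)C(C)C
Why: Imidazole-mediated O-silylation of the remaining phenol, which gives a bulky silyl ether that neither directs lithiation nor migrates and is later cleaved by fluoride without touching benzyl groups.

Step 3
Reactants: 5 1-(benzyloxy)-3-fluoro-5-(triisopropylsilyloxy)benzene; 6 methylmagnesium bromide; 7 carbon dioxide
Product: 11 2-(benzyloxy)-6-methyl-4-(triisopropylsilyloxy)benzoic acid, via aryllithium 8 (not isolated), via aryne 9 (not isolated), via arylmagnesium bromide 10 (not isolated)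
Conditions: n-BuLi (1.05 equiv), THF, −78 °C; MeMgBr (3 equiv), −78 °C → rt; CO2 (g), −20 °C → rt; aq. HCl
Reagents that add atoms: methylmagnesium bromide (6), C[Mg]Br; carbon dioxide (7), O=C=O
Why: n-BuLi should remove the ring hydrogen flanked by fluorine and the benzyloxy group (future a1) to give aryllithium 8, which persists at −78 °C. On warming in the presence of excess MeMgBr it loses LiF to give the 3-alkoxyaryne 9 (triple bond a1–a6), which is carbometalated to arylmagnesium 10 and then carboxylated at a1. The closest known reaction type is aryne generation from an ortho-lithiated fluoroarene with Grignard addition to the 3-alkoxyaryne and electrophilic quench of the resulting arylmagnesium, as used for 6-alkylsalicylic acids. No ring is closed and no stereocentre is formed. Two selectivities are needed: the lithiation site is secured because that C–H is acidified by both fluorine and oxygen and lithium is chelated by the benzyl ether, whereas the hydrogen next to the hindered, non-coordinating silyl ether and the benzylic CH2 react far more slowly with n-BuLi at −78 °C. The orientation of addition is secured by the a2 oxygen, since methyl bonds to the remote aryne carbon a6 so that the carbanion sits at a1 beside the electron-withdrawing C–O bond.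

Step 4
Reactants: 11 2-(benzyloxy)-6-methyl-4-(triisopropylsilyloxy)benzoic acid; 2 benzyl bromide
Product: 12 benzyl 2-(benzyloxy)-6-methyl-4-(triisopropylsilyloxy)benzoate
Conditions: BnBr, KHCO3, DMF, rt
Reagents that add atoms: benzyl bromide (2), BrCc1ccccc1
Why: SN2 O-alkylation of the carboxylate, which takes place at the benzylic carbon and is therefore insensitive to the two ortho substituents, with a base too weak to disturb the aryl silyl ether.

Step 5
Reactants: 12 benzyl 2-(benzyloxy)-6-methyl-4-(triisopropylsilyloxy)benzoate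
Product: 13 benzyl 2-(benzyloxy)-4-hydroxy-6-methylbenzoate
Conditions: Bu4NF, AcOH, THF, 0 °C
Reagents that add atoms: none
Why: Fluoride-induced desilylation driven by the Si–F bond, buffered with acetic acid so that the liberated phenoxide is protonated at once and the benzyl ester and ether stay intact.

Step 6
Reactants: 13 benzyl 2-(benzyloxy)-4-hydroxy-6-methylbenzoate; 11 2-(benzyloxy)-6-methyl-4-(triisopropylsilyloxy)benzoic acid
Product: 14 benzyl 2-(benzyloxy)-4-{[2-(benzyloxy)-6-methyl-4-(triisopropylsilyloxy)benzoyl]oxy}-6-methylbenzoate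
Conditions: DCC, DMAP (cat.), CH2Cl2, 0 °C → rt
Reagents that add atoms: none
Why: Steglich esterification, in which DMAP carries the acyl group of the di-ortho-substituted acid from its O-acylisourea to the unhindered a4 phenol under neutral conditions that the silyl ether tolerates.

Step 7
Reactants: 14 benzyl 2-(benzyloxy)-4-{[2-(benzyloxy)-6-methyl-4-(triisopropylsilyloxy)benzoyl]oxy}-6-methylbenzoate
Product: 15 benzyl 2-(benzyloxy)-4-{[2-(benzyloxy)-4-hydroxy-6-methylbenzoyl]oxy}-6-methylbenzoate
Conditions: Bu4NF, AcOH, THF, 0 °C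
Reagents that add atoms: none
Why: Buffered fluoride desilylation as in step 5, where the aryl ester should survive because its carbonyl is shielded by the b2 benzyloxy and b6 methyl groups and no free phenoxide accumulates.

Step 8
Reactants: 16 2,4-dihydroxy-6-methylbenzaldehyde; 2 benzyl bromide
Product: 17 2,4-bis(benzyloxy)-6-methylbenzaldehyde
Conditions: BnBr (2.5 equiv), K2CO3, DMF, 60 °C
Reagents that add atoms: benzyl bromide (2), BrCc1ccccc1
Why: Double Williamson etherification, with heating and excess halide to alkylate also the hydroxyl that is hydrogen-bonded to the aldehyde.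

Step 9
Reactants: 17 2,4-bis(benzyloxy)-6-methylbenzaldehyde; 18 3-chloroperoxybenzoic acid
Product: 20 2,4-bis(benzyloxy)-6-methylphenol, via aryl formate 19 (not isolated)
Conditions: mCPBA, CH2Cl2, 0 °C → rt; then K2CO3, MeOH, rt
Reagents that add atoms: 3-chloroperoxybenzoic acid (18), OOC(=O)c1cccc(Cl)c1
Why: Baeyer–Villiger oxidation of an electron-rich benzaldehyde (Dakin-type), in which the 2,4-dialkoxyaryl group migrates in preference to hydrogen and the resulting formate is methanolysed to the phenol.

Step 10
Reactants: 20 2,4-bis(benzyloxy)-6-methylphenol; 2 benzyl bromide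
Product: 21 1,2,5-tris(benzyloxy)-3-methylbenzene
Conditions: BnBr, K2CO3, DMF, 50 °C, under argon
Reagents that add atoms: benzyl bromide (2), BrCc1ccccc1
Why: Williamson etherification of the new phenol, run under inert gas because the para-alkoxyphenol is sensitive to air in base.

Step 11
Reactants: 21 1,2,5-tris(benzyloxy)-3-methylbenzene; 22 N,N-dimethylformamide
Product: 24 2,4,5-tris(benzyloxy)-6-methylbenzaldehyde, via iminium chloride 23 (not isolated)
Conditions: POCl3, DMF, 0 → 70 °C; then H2O
Reagents that add atoms: N,N-dimethylformamide (22), CN(C)C=O; water, O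
Why: Vilsmeier–Haack formylation, expected at C4 of 21 because this carbon is para to the C1 benzyloxy group and ortho to the C5 one, whereas C6 lies between two benzyloxy groups, a type of position that 1,2,4-trialkoxybenzenes and 3,5-dialkoxytoluenes leave largely unattacked.

Step 12
Reactants: 24 2,4,5-tris(benzyloxy)-6-methylbenzaldehyde; 25 sodium chlorite
Product: 26 2,4,5-tris(benzyloxy)-6-methylbenzoic acid
Conditions: NaClO2, NaH2PO4, 2-methyl-2-butene, t-BuOH/THF/H2O, rt
Reagents that add atoms: sodium chlorite (25), [Na+].[O-]Cl=O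
Why: Pinnick oxidation, which converts hindered aryl aldehydes to acids while the alkene scavenger removes hypochlorous acid before it can chlorinate the electron-rich ring.

Step 13
Reactants: 15 benzyl 2-(benzyloxy)-4-{[2-(benzyloxy)-4-hydroxy-6-methylbenzoyl]oxy}-6-methylbenzoate; 26 2,4,5-tris(benzyloxy)-6-methylbenzoic acid
Product: 27 benzyl 2-(benzyloxy)-4-{[2-(benzyloxy)-6-methyl-4-{[2,4,5-tris(benzyloxy)-6-methylbenzoyl]oxy}benzoyl]oxy}-6-methylbenzoate
Conditions: DCC, DMAP (cat.), CH2Cl2, rt
Reagents that add atoms: none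
Why: Steglich esterification of the b4 phenol with the ring C acid, where the existing aryl ester is too hindered to be transacylated by DMAP.

Step 14
Reactants: 27 benzyl 2-(benzyloxy)-4-{[2-(benzyloxy)-6-methyl-4-{[2,4,5-tris(benzyloxy)-6-methylbenzoyl]oxy}benzoyl]oxy}-6-methylbenzoate
Product: 28 2-hydroxy-4-{[2-hydroxy-6-methyl-4-{[2,4,5-trihydroxy-6-methylbenzoyl]oxy}benzoyl]oxy}-6-methylbenzoic acid (CNP0248995.0)
Conditions: H2 (1 atm), 10% Pd/C, EtOAc/THF, rt; filtration and isolation under argon
Reagents that add atoms: none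
Why: Heterogeneous catalytic hydrogenolysis cleaves the five benzyl ethers and the benzyl ester under neutral conditions that leave both aryl ester links untouched, and inert handling protects the oxidisable trihydroxy ring C.

Compound list
1 | 5-fluorobenzene-1,3-diol | Oc1cc(O)cc(F)c1 | starting material
2 | benzyl bromide | BrCc1ccccc1 | starting material
3 | 3-(benzyloxy)-5-fluorophenol | Oc1cc(F)cc(OCc2ccccc2)c1 | intermediate
4 | triisopropylsilyl chloride | CC(C)[Si](Cl)(C(C)C)C(C)C | starting material
5 | 1-(benzyloxy)-3-fluoro-5-(triisopropylsilyloxy)benzene | Fc1cc(O[Si](C(C)C)(C(C)C)C(C)C)cc(OCc2ccccc2)c1 | intermediate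
6 | methylmagnesium bromide | C[Mg]Br | starting material
7 | carbon dioxide | O=C=O | starting material
8 | [2-(benzyloxy)-6-fluoro-4-(triisopropylsilyloxy)phenyl]lithium | [Li]c1c(F)cc(O[Si](C(C)C)(C(C)C)C(C)C)cc1OCc1ccccc1 | intermediate
9 | 3-(benzyloxy)-5-(triisopropylsilyloxy)benzyne (1,2-didehydrobenzene) | C1(OCc2ccccc2)=CC(O[Si](C(C)C)(C(C)C)C(C)C)=CC#C1 | intermediate
10 | [2-(benzyloxy)-6-methyl-4-(triisopropylsilyloxy)phenyl]magnesium bromide | Cc1cc(O[Si](C(C)C)(C(C)C)C(C)C)cc(OCc2ccccc2)c1[Mg]Br | intermediate
11 | 2-(benzyloxy)-6-methyl-4-(triisopropylsilyloxy)benzoic acid | Cc1cc(O[Si](C(C)C)(C(C)C)C(C)C)cc(OCc2ccccc2)c1C(=O)O | intermediate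
12 | benzyl 2-(benzyloxy)-6-methyl-4-(triisopropylsilyloxy)benzoate | Cc1cc(O[Si](C(C)C)(C(C)C)C(C)C)cc(OCc2ccccc2)c1C(=O)OCc1ccccc1 | intermediate
13 | benzyl 2-(benzyloxy)-4-hydroxy-6-methylbenzoate | Cc1cc(O)cc(OCc2ccccc2)c1C(=O)OCc1ccccc1 | intermediate
14 | benzyl 2-(benzyloxy)-4-{[2-(benzyloxy)-6-methyl-4-(triisopropylsilyloxy)benzoyl]oxy}-6-methylbenzoate | Cc1cc(OC(=O)c2c(C)cc(O[Si](C(C)C)(C(C)C)C(C)C)cc2OCc2ccccc2)cc(OCc2ccccc2)c1C(=O)OCc1ccccc1 | intermediate
15 | benzyl 2-(benzyloxy)-4-{[2-(benzyloxy)-4-hydroxy-6-methylbenzoyl]oxy}-6-methylbenzoate | Cc1cc(OC(=O)c2c(C)cc(O)cc2OCc2ccccc2)cc(OCc2ccccc2)c1C(=O)OCc1ccccc1 | intermediate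
16 | 2,4-dihydroxy-6-methylbenzaldehyde | Cc1cc(O)cc(O)c1C=O | starting material
17 | 2,4-bis(benzyloxy)-6-methylbenzaldehyde | Cc1cc(OCc2ccccc2)cc(OCc2ccccc2)c1C=O | intermediate
18 | 3-chloroperoxybenzoic acid | OOC(=O)c1cccc(Cl)c1 | starting material
19 | 2,4-bis(benzyloxy)-6-methylphenyl formate | Cc1cc(OCc2ccccc2)cc(OCc2ccccc2)c1OC=O | intermediate
20 | 2,4-bis(benzyloxy)-6-methylphenol | Cc1cc(OCc2ccccc2)cc(OCc2ccccc2)c1O | intermediate
21 | 1,2,5-tris(benzyloxy)-3-methylbenzene | Cc1cc(OCc2ccccc2)cc(OCc2ccccc2)c1OCc1ccccc1 | intermediate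
22 | N,N-dimethylformamide | CN(C)C=O | starting material
23 | N-{[2,4,5-tris(benzyloxy)-6-methylphenyl]methylidene}-N-methylmethanaminium chloride | C[N+](C)=Cc1c(C)c(OCc2ccccc2)c(OCc2ccccc2)cc1OCc1ccccc1.[Cl-] | intermediate
24 | 2,4,5-tris(benzyloxy)-6-methylbenzaldehyde | Cc1c(OCc2ccccc2)c(OCc2ccccc2)cc(OCc2ccccc2)c1C=O | intermediate
25 | sodium chlorite | [Na+].[O-]Cl=O | starting material
26 | 2,4,5-tris(benzyloxy)-6-methylbenzoic acid | Cc1c(OCc2ccccc2)c(OCc2ccccc2)cc(OCc2ccccc2)c1C(=O)O | intermediate
27 | benzyl 2-(benzyloxy)-4-{[2-(benzyloxy)-6-methyl-4-{[2,4,5-tris(benzyloxy)-6-methylbenzoyl]oxy}benzoyl]oxy}-6-methylbenzoate | Cc1cc(OC(=O)c2c(C)cc(OC(=O)c3c(OCc4ccccc4)cc(OCc4ccccc4)c(OCc4ccccc4)c3C)cc2OCc2ccccc2)cc(OCc2ccccc2)c1C(=O)OCc1ccccc1 | intermediate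
28 | 2-hydroxy-4-{[2-hydroxy-6-methyl-4-{[2,4,5-trihydroxy-6-methylbenzoyl]oxy}benzoyl]oxy}-6-methylbenzoic acid | Cc1cc(OC(=O)c2c(C)cc(OC(=O)c3c(O)cc(O)c(O)c3C)cc2O)cc(O)c1C(=O)O | target

Total step count: 14. Longest linear sequence: 9 steps (steps 1 to 7, then 13 and 14); the ring C branch (steps 8 to 12) joins at step 13.

Steps most likely to fail

Step 3. Three things may go wrong.
- Metalation may occur at the benzylic methylene (followed by Wittig rearrangement) or next to the silyl ether.
- The aryllithium may add to the aryne and give biaryls.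
- Loss of LiF may be incomplete, so that a fluoro acid is formed on carboxylation.

The fallback avoids the aryne altogether. It sets out from 16 and comes back at 11. Selective silylation of the hydroxyl that is not hydrogen-bonded to the aldehyde (TIPSCl 4, imidazole, CH2Cl2, 0 °C) should give 2-hydroxy-6-methyl-4-(triisopropylsilyloxy)benzaldehyde F1. Williamson benzylation of the chelated hydroxyl (BnBr 2, K2CO3, MeCN, 60 °C) should give 2-(benzyloxy)-6-methyl-4-(triisopropylsilyloxy)benzaldehyde F2. Pinnick oxidation (NaClO2, NaH2PO4, 2-methyl-2-butene) then gives acid 11.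

Step 11. Formylation may take place between the two benzyloxy groups, or the crowded position may react so slowly that benzyl ethers are lost in hot POCl3/DMF. The fallback replaces formylation and oxidation by halogenation and carboxylation. It sets out from 21 and comes back at 26. Bromination with the small electrophile NBS (MeCN, 0 °C), directed para to the C1 benzyloxy group, should give 1,2,5-tris(benzyloxy)-4-bromo-3-methylbenzene F3, whose substitution pattern can be confirmed before going on. Bromine–lithium exchange (n-BuLi, THF, −78 °C) gives [2,4,5-tris(benzyloxy)-6-methylphenyl]lithium F4, which is not isolated but quenched with CO2 and acidified (aq. HCl) to give acid 26.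

Step 13. Acyl transfer from the crowded O-acylisourea of the ring C acid may be slow, so that rearrangement to the N-acylurea wins. The fallback uses a preformed acylating agent. It sets out from 26 and comes back at 27. Oxalyl chloride with catalytic DMF (CH2Cl2, 0 °C → rt) converts 26 into 2,4,5-tris(benzyloxy)-6-methylbenzoyl chloride F5. After removal of volatiles, F5 acylates phenol 15 in the presence of Et3N and catalytic DMAP (CH2Cl2, 0 °C → rt) to give 27.

Further compounds
F1 | step 3 | 2-hydroxy-6-methyl-4-(triisopropylsilyloxy)benzaldehyde | Cc1cc(O[Si](C(C)C)(C(C)C)C(C)C)cc(O)c1C=O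
F2 | step 3 | 2-(benzyloxy)-6-methyl-4-(triisopropylsilyloxy)benzaldehyde | Cc1cc(O[Si](C(C)C)(C(C)C)C(C)C)cc(OCc2ccccc2)c1C=O
F3 | step 11 | 1,2,5-tris(benzyloxy)-4-bromo-3-methylbenzene | Cc1c(Br)c(OCc2ccccc2)cc(OCc2ccccc2)c1OCc1ccccc1
F4 | step 11 | [2,4,5-tris(benzyloxy)-6-methylphenyl]lithium | [Li]c1c(C)c(OCc2ccccc2)c(OCc2ccccc2)cc1OCc1ccccc1
F5 | step 13 | 2,4,5-tris(benzyloxy)-6-methylbenzoyl chloride | Cc1c(OCc2ccccc2)c(OCc2ccccc2)cc(OCc2ccccc2)c1C(=O)Cl
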